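**Retrosynthetic overview**

1. Target 27 ⇐ diol 26 (double isobutyrylation) ⇐ 25 (desilylation) ⇐ 21 (C11 methylenation): the exocyclic C11=C13 methylene and both esters are added only after both rings exist.
2. 21 ⇐ 20 by ring-closing metathesis: ring B (C5–C10) holds a single alkene, the tetrasubstituted C5=C10 bond flanked by the C4 and C6 stereocentres, and is closed at that bond from a cis-4,5-disubstituted γ-lactone carrying a methallyl group on C8 and a 2-substituted allylic silyl ether on C7.
3. 20 ⇐ hydroxy ester 19 (lactonisation, ring A) ⇐ aldehyde 16 + methallyl unit 17 (reagent-controlled allylboration sets C8).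
4. 16 ⇐ Evans syn-aldol of succinate imide 11 with enal 7 (sets C6 and C7); 7 ⇐ (S)-citronellal 1 (supplies C4 and the C1–C6 chain; C5 methylidene from formaldehyde).
5. Ring order: lactone ring A first (step 12), cyclohexene ring B second (step 13).

Key step: step 13

Remark (numbering): C1–C4 = side chain (C1 carries the primary oxygen, C15 = methyl on C4); C5–C10 = ring B (C14 = methyl on C10); C11, C12, C13 = lactone α-carbon, carbonyl and exocyclic methylene; ring A = lactone (C7, C8, O, C12, C11).
Remark (assumption): 8, 9 and 17 (as its THF solution) are taken as purchased; the primary silyl group is tert-butyldiphenylsilyl so that it survives the acid of steps 4 and 12.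

**Route**

Step 1
Reactants: 1 (S)-citronellal
Product: 2 (6S)-8,8-dimethoxy-2,6-dimethyloct-2-ene
Conditions: HC(OMe)3, MeOH, PPTS (cat.), 23 °C
Reagents that add atoms: trimethyl orthoformate, COC(OC)OC; methanol, CO
Why: Acid-catalysed acetalisation with orthoformate as dehydrating agent masks the aldehyde before ozonolysis, the mild pyridinium acid avoiding the carbonyl-ene cyclisation of citronellal and leaving the chiral-pool C4 centre untouched.

Step 2
Reactants: 2 (6S)-8,8-dimethoxy-2,6-dimethyloct-2-ene
Product: 4 (4S)-6,6-dimethoxy-4-methylhexan-1-ol, via secondary ozonide 3 (not isolated)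
Conditions: O3, CH2Cl2, −78 °C; then MeOH, NaBH4, −78 → 23 °C
Reagents that add atoms: ozone, [O-][O+]=O
Why: Ozonolysis of the only alkene with reductive borohydride work-up of the ozonide gives the primary alcohol that becomes C1–O; no stereocentre is formed.

Step 3
Reactants: 4 (4S)-6,6-dimethoxy-4-methylhexan-1-ol
Product: 5 tert-butyl{[(4S)-6,6-dimethoxy-4-methylhexyl]oxy}diphenylsilane
Conditions: TBDPSCl, imidazole, CH2Cl2, 0 → 23 °C
Reagents that add atoms: tert-butyl(chloro)diphenylsilane, CC(C)(C)[Si](Cl)(c1ccccc1)c1ccccc1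
Why: Standard silyl ether formation with a group robust enough for the later aqueous and anhydrous acid steps.

Step 4
Reactants: 5 tert-butyl{[(4S)-6,6-dimethoxy-4-methylhexyl]oxy}diphenylsilane
Product: 6 (3S)-6-[(tert-butyldiphenylsilyl)oxy]-3-methylhexanal
Conditions: 1 M aq. HCl, THF, 23 °C
Reagents that add atoms: water, O
Why: Acid hydrolysis of the dimethyl acetal liberates the aldehyde while the diphenyl-substituted silyl ether is stable to dilute aqueous acid.

Step 5
Reactants: 6 (3S)-6-[(tert-butyldiphenylsilyl)oxy]-3-methylhexanal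
Product: 7 (3S)-6-[(tert-butyldiphenylsilyl)oxy]-3-methyl-2-methylidenehexanal
Conditions: 37% aq. CH2O, pyrrolidine (10 mol %), propionic acid (10 mol %), i-PrOH, 45 °C
Reagents that add atoms: formaldehyde, C=O
Why: Organocatalytic α-methylenation (Mannich condensation of the pyrrolidine enamine with the formaldehyde iminium, then β-elimination of the amine) installs the C5 methylidene, and C4 should keep its configuration because it lies outside the enamine if the reaction is stopped at full conversion.

Step 6
Reactants: 8 4-tert-butoxy-4-oxobutanoic acid; 9 (4S)-4-benzyl-1,3-oxazolidin-2-one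
Product: 11 tert-butyl 4-[(4S)-4-benzyl-2-oxo-1,3-oxazolidin-3-yl]-4-oxobutanoate, via mixed pivalic anhydride 10 (not isolated)
Conditions: PivCl, Et3N, THF, −20 °C; then 9, LiCl, −20 → 23 °C
Reagents that add atoms: none
Why: N-Acylation of the oxazolidinone through the mixed pivalic anhydride (LiCl/Et3N activation) is the standard way to load a carboxylic acid on the auxiliary.

Step 7
Reactants: 11 tert-butyl 4-[(4S)-4-benzyl-2-oxo-1,3-oxazolidin-3-yl]-4-oxobutanoate; 7 (3S)-6-[(tert-butyldiphenylsilyl)oxy]-3-methyl-2-methylidenehexanal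
Product: 13 tert-butyl (3S,4S,6S)-3-{[(4S)-4-benzyl-2-oxo-1,3-oxazolidin-3-yl]carbonyl}-9-[(tert-butyldiphenylsilyl)oxy]-4-hydroxy-6-methyl-5-methylidenenonanoate, via dibutylboron Z-enolate 12 (not isolated)
Conditions: 11, Bu2BOTf, i-Pr2NEt, CH2Cl2, −78 → 0 °C; then 7, −78 → 0 °C; pH 7 buffer (NaH2PO4/Na2HPO4), MeOH, 30% H2O2, 0 °C
Reagents that add atoms: none
Why: Evans syn-aldol in which soft enolisation gives the Z-boron enolate of the imide only (not of the ester), which adds to the enal through a closed chair (Zimmerman–Traxler) transition state on the face away from the benzyl group, setting C7 (S) and C6 (S) syn to one another, the tert-butyl ester being chosen because it resists lactonisation onto the new C6 hydroxyl.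

Step 8
Reactants: 13 aldol adduct
Product: 14 tert-butyl (3S,4S,6S)-3-{[(4S)-4-benzyl-2-oxo-1,3-oxazolidin-3-yl]carbonyl}-4-[(tert-butyldimethylsilyl)oxy]-9-[(tert-butyldiphenylsilyl)oxy]-6-methyl-5-methylidenenonanoate
Conditions: TBSOTf, 2,6-lutidine, CH2Cl2, −78 → 0 °C
Reagents that add atoms: tert-butyldimethylsilyl trifluoromethanesulfonate, CC(C)(C)[Si](C)(C)OS(=O)(=O)C(F)(F)F
Why: Silyl triflate silylation of the hindered allylic alcohol blocks retro-aldol and 6,12-lactonisation and fixes O6 as the ether carried through the key step.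

Step 9
Reactants: 14 silylated aldol adduct
Product: 15 tert-butyl (3S,4S,6S)-4-[(tert-butyldimethylsilyl)oxy]-9-[(tert-butyldiphenylsilyl)oxy]-3-[(ethylsulfanyl)carbonyl]-6-methyl-5-methylidenenonanoate
Conditions: EtSH, n-BuLi, THF, 0 °C
Reagents that add atoms: ethanethiol, CCS (used as lithium ethanethiolate, [Li+].CC[S-])
Why: Transthioesterification, in which the soft thiolate attacks the exocyclic imide carbonyl of the hindered β-silyloxy adduct and releases the auxiliary without creating a C8 alkoxide that could lactonise or take over the silyl group.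

Step 10
Reactants: 15 thioester
Product: 16 tert-butyl (3S,4S,6S)-4-[(tert-butyldimethylsilyl)oxy]-9-[(tert-butyldiphenylsilyl)oxy]-3-formyl-6-methyl-5-methylidenenonanoate
Conditions: i-Bu2AlH (1.2 equiv), CH2Cl2, −78 °C; aq. potassium sodium tartrate
Reagents that add atoms: none
Why: Partial reduction of a thioester with i-Bu2AlH stops at the aldehyde because the aluminium hemithioacetal is stable at −78 °C, the hindered tert-butyl ester is untouched, and the aldehyde is used at once to avoid epimerisation at C7.

Step 11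
Reactants: 16 C8 aldehyde; 17 2-methylallylmagnesium chloride
Product: 19 tert-butyl (3R,4S,6S)-4-[(tert-butyldimethylsilyl)oxy]-9-[(tert-butyldiphenylsilyl)oxy]-3-[(1R)-1-hydroxy-3-methylbut-3-en-1-yl]-6-methyl-5-methylidenenonanoate, via B-methallyl-diisopinocampheylborane 18 (not isolated)
Conditions: (+)-Ipc2BOMe [from (−)-α-pinene], 17, Et2O, 0 → 23 °C; then 16, −78 °C; aq. NaHCO3, 30% H2O2, 0 → 23 °C
Reagents that add atoms: none
Why: Asymmetric allylboration of the Brown type, in which the B-methallyl borane from (−)-α-pinene transfers the methallyl group through a chair transition state to the Re face of the C8 aldehyde, setting C8 (R; 7,8-anti and 6,8-anti) under reagent control against the modest Felkin preference of the substrate, while the ester is not attacked.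

Step 12
Reactants: 19 γ-hydroxy tert-butyl ester
Product: 20 (4R,5R)-4-{(1S,3S)-1-[(tert-butyldimethylsilyl)oxy]-6-[(tert-butyldiphenylsilyl)oxy]-3-methyl-2-methylidenehexyl}-5-(2-methylprop-2-en-1-yl)oxolan-2-one (lactone diene)
Conditions: CSA (0.2 equiv), CH2Cl2, 23 °C
Reagents that add atoms: none
Why: Acid-catalysed intramolecular transesterification (5-exo-trig) closes ring A with retention at C8 and gives the cis-4,5-disubstituted lactone because C7 and C8 were set anti in the open chain, only the 8,12-lactone being possible since O6 is silylated.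

Step 13
Reactants: 20 lactone diene
Product: 21 (3aR,4S,7aR)-4-[(tert-butyldimethylsilyl)oxy]-5-{(2S)-5-[(tert-butyldiphenylsilyl)oxy]pentan-2-yl}-6-methyl-3a,4,7,7a-tetrahydro-1-benzofuran-2(3H)-one
Conditions: RuCl2(=CH-C6H4-2-OiPr)(1,3-di-o-tolylimidazolidin-2-ylidene) (2 × 10 mol %), 2,6-dichloro-1,4-benzoquinone (20 mol %), toluene (0.005 M), 100 °C, Ar sparge
Reagents that add atoms: none
Why: Ring-closing olefin metathesis, in which the ruthenium carbene first exchanges onto the less hindered methallyl alkene to give the C10 alkylidene, this adds across the C5 methylidene in a [2+2] cycloaddition, and cycloreversion of the ruthenacyclobutane forms the C5=C10 bond with overall loss of ethylene. The closest known reaction type is metathesis closure of dienes built from two 1,1-disubstituted alkenes to tetrasubstituted cycloalkenes with N-heterocyclic-carbene ruthenium catalysts, for which the less bulky N-o-tolyl ligand of this phosphine-free second-generation catalyst is suited. Ring B, the six-membered carbocycle, is closed in this single event as a cis-annulation onto ring A, both alkene carbons ending inside the new ring. No stereocentre is created, and C4, C6, C7 and C8 are carried through unchanged. The step needs cyclisation to win over oligomerisation and double-bond migration, which high dilution, removal of ethylene, the quinone additive and the cis arrangement of the two arms on C7 and C8 should secure. The lactone still lacks its exocyclic methylene, so no acrylate-type alkene can trap the carbene.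

Step 14
Reactants: 21 bicyclic lactone
Product: 23 (3aR,4S,7aR)-4-[(tert-butyldimethylsilyl)oxy]-5-{(2S)-5-[(tert-butyldiphenylsilyl)oxy]pentan-2-yl}-3-[(dimethylamino)methyl]-6-methyl-3a,4,7,7a-tetrahydro-1-benzofuran-2(3H)-one (C3 epimer from convex-face attack drawn), via lithium enolate 22 (not isolated)
Conditions: LiN(SiMe3)2, THF, −78 °C; then CH2=NMe2+ I−, −78 → 23 °C
Reagents that add atoms: N,N-dimethylmethyleneiminium iodide, C=[N+](C)C.[I-]
Why: Kinetic lithium enolate formation at C11 and Mannich reaction with the preformed iminium salt from the convex face, the new C11 centre being destroyed in step 15, is the standard first half of lactone α-methylenation.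

Step 15
Reactants: 23 Mannich base
Product: 25 (3aR,4S,7aR)-4-[(tert-butyldimethylsilyl)oxy]-5-{(2S)-5-[(tert-butyldiphenylsilyl)oxy]pentan-2-yl}-6-methyl-3-methylidene-3a,4,7,7a-tetrahydro-1-benzofuran-2(3H)-one, via trimethylammonium iodide 24 (not isolated)
Conditions: MeI, MeOH, 23 °C; then sat. aq. NaHCO3, CH2Cl2, 23 °C
Reagents that add atoms: none
Why: Exhaustive N-methylation followed by base-induced β-elimination of trimethylamine (Hofmann-type, E1cB) generates the exocyclic C11=C13 alkene under conditions too mild to epimerise C7 or open the lactone.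

Step 16
Reactants: 25 bis-silyl α-methylene lactone
Product: 26 (3aS,4S,7aR)-4-hydroxy-5-[(2S)-5-hydroxypentan-2-yl]-6-methyl-3-methylidene-3a,4,7,7a-tetrahydro-1-benzofuran-2(3H)-one (3a descriptor changes by priority only)
Conditions: HF·pyridine, pyridine, THF, 0 → 23 °C
Reagents that add atoms: none
Why: Fluoride-mediated cleavage of both silyl ethers in buffered HF·pyridine, which is weakly acidic and should spare the α-methylene lactone and not equilibrate the 8,12-lactone with the 6,12-isomer.

Step 17
Reactants: 26 diol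
Product: 27 (3aR,4S,7aR)-6-methyl-3-methylidene-5-[(2S)-5-(2-methylpropanoyloxy)pentan-2-yl]-2-oxo-2,3,3a,4,7,7a-hexahydro-1-benzofuran-4-yl 2-methylpropanoate (target)
Conditions: (i-PrCO)2O, DMAP, Et3N, CH2Cl2, 0 → 23 °C
Reagents that add atoms: isobutyric anhydride, CC(C)C(=O)OC(=O)C(C)C
Why: DMAP-catalysed acylation via the acylpyridinium esterifies the primary C1 and the hindered allylic C6 hydroxyl without touching any stereocentre, and the short, cold, weakly basic conditions should not induce translactonisation.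

**Compound list**

1 | (S)-citronellal, (3S)-3,7-dimethyloct-6-enal | C[C@@H](CCC=C(C)C)CC=O | starting material
2 | (6S)-8,8-dimethoxy-2,6-dimethyloct-2-ene | COC(OC)C[C@@H](C)CCC=C(C)C | intermediate
3 | 3-[(3S)-5,5-dimethoxy-3-methylpentyl]-5,5-dimethyl-1,2,4-trioxolane (secondary ozonide, epimers at the ring carbon) | COC(OC)C[C@@H](C)CCC1OOC(C)(C)O1 | intermediate (not isolated)
4 | (4S)-6,6-dimethoxy-4-methylhexan-1-ol | COC(OC)C[C@@H](C)CCCO | intermediate
5 | tert-butyl{[(4S)-6,6-dimethoxy-4-methylhexyl]oxy}diphenylsilane | COC(OC)C[C@@H](C)CCCO[Si](c1ccccc1)(c1ccccc1)C(C)(C)C | intermediate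
6 | (3S)-6-[(tert-butyldiphenylsilyl)oxy]-3-methylhexanal | O=CC[C@@H](C)CCCO[Si](c1ccccc1)(c1ccccc1)C(C)(C)C | intermediate
7 | (3S)-6-[(tert-butyldiphenylsilyl)oxy]-3-methyl-2-methylidenehexanal | C=C(C=O)[C@@H](C)CCCO[Si](c1ccccc1)(c1ccccc1)C(C)(C)C | intermediate
8 | 4-tert-butoxy-4-oxobutanoic acid (mono-tert-butyl succinate) | CC(C)(C)OC(=O)CCC(=O)O | starting material
9 | (4S)-4-benzyl-1,3-oxazolidin-2-one | O=C1N[C@@H](Cc2ccccc2)CO1 | starting material
10 | 4-tert-butoxy-4-oxobutanoic pivalic anhydride | CC(C)(C)C(=O)OC(=O)CCC(=O)OC(C)(C)C | intermediate (not isolated)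
11 | tert-butyl 4-[(4S)-4-benzyl-2-oxo-1,3-oxazolidin-3-yl]-4-oxobutanoate | O=C1OC[C@H](Cc2ccccc2)N1C(=O)CCC(=O)OC(C)(C)C | intermediate
12 | dibutylboron (Z)-enolate of 11 | CCCCB(CCCC)O/C(=C\CC(=O)OC(C)(C)C)N1[C@@H](Cc2ccccc2)COC1=O | intermediate (not isolated)
13 | syn-aldol adduct (3S,4S,6S; free C6 hydroxyl) | O=C1OC[C@H](Cc2ccccc2)N1C(=O)[C@@H](CC(=O)OC(C)(C)C)[C@H](O)C(=C)[C@@H](C)CCCO[Si](c1ccccc1)(c1ccccc1)C(C)(C)C | intermediate
14 | C6 tert-butyldimethylsilyl ether of 13 | O=C1OC[C@H](Cc2ccccc2)N1C(=O)[C@@H](CC(=O)OC(C)(C)C)[C@H](O[Si](C)(C)C(C)(C)C)C(=C)[C@@H](C)CCCO[Si](c1ccccc1)(c1ccccc1)C(C)(C)C | intermediate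
15 | S-ethyl thioester (3S,4S,6S) | CCSC(=O)[C@@H](CC(=O)OC(C)(C)C)[C@H](O[Si](C)(C)C(C)(C)C)C(=C)[C@@H](C)CCCO[Si](c1ccccc1)(c1ccccc1)C(C)(C)C | intermediate
16 | C8 aldehyde (3S,4S,6S) | O=C[C@@H](CC(=O)OC(C)(C)C)[C@H](O[Si](C)(C)C(C)(C)C)C(=C)[C@@H](C)CCCO[Si](c1ccccc1)(c1ccccc1)C(C)(C)C | intermediate
17 | 2-methylallylmagnesium chloride | C=C(C)C[Mg]Cl | starting material
18 | B-(2-methylallyl)diisopinocampheylborane, isopinocampheyl groups from (−)-α-pinene (configured as in (+)-isopinocampheol) | C=C(C)CB([C@H]1C[C@H]2C[C@@H]([C@@H]1C)C2(C)C)[C@H]1C[C@H]2C[C@@H]([C@@H]1C)C2(C)C | intermediate (not isolated)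
19 | γ-hydroxy tert-butyl ester (3R,4S,6S,1′R) | C=C(C)C[C@@H](O)[C@@H](CC(=O)OC(C)(C)C)[C@H](O[Si](C)(C)C(C)(C)C)C(=C)[C@@H](C)CCCO[Si](c1ccccc1)(c1ccccc1)C(C)(C)C | intermediate
20 | lactone diene, (4R,5R)-oxolan-2-one with (1S,3S) side chain on C4 and methallyl on C5 | C=C(C)C[C@H]1OC(=O)C[C@H]1[C@H](O[Si](C)(C)C(C)(C)C)C(=C)[C@@H](C)CCCO[Si](c1ccccc1)(c1ccccc1)C(C)(C)C | intermediate
21 | bis-silyl bicyclic lactone (3aR,4S,7aR) | C1C(=O)O[C@@H]2CC(C)=C([C@@H](C)CCCO[Si](c3ccccc3)(c3ccccc3)C(C)(C)C)[C@@H](O[Si](C)(C)C(C)(C)C)[C@H]12 | intermediate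
22 | lithium enolate of 21 | C1=C([O-])O[C@@H]2CC(C)=C([C@@H](C)CCCO[Si](c3ccccc3)(c3ccccc3)C(C)(C)C)[C@@H](O[Si](C)(C)C(C)(C)C)[C@H]12.[Li+] | intermediate (not isolated)
23 | 3-[(dimethylamino)methyl] lactone (Mannich base) | CN(C)C[C@H]1C(=O)O[C@@H]2CC(C)=C([C@@H](C)CCCO[Si](c3ccccc3)(c3ccccc3)C(C)(C)C)[C@@H](O[Si](C)(C)C(C)(C)C)[C@H]12 | intermediate
24 | trimethylammonium iodide of 23 | C[N+](C)(C)C[C@H]1C(=O)O[C@@H]2CC(C)=C([C@@H](C)CCCO[Si](c3ccccc3)(c3ccccc3)C(C)(C)C)[C@@H](O[Si](C)(C)C(C)(C)C)[C@H]12.[I-] | intermediate (not isolated)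
25 | bis-silyl α-methylene lactone (3aR,4S,7aR) | C=C1C(=O)O[C@@H]2CC(C)=C([C@@H](C)CCCO[Si](c3ccccc3)(c3ccccc3)C(C)(C)C)[C@@H](O[Si](C)(C)C(C)(C)C)[C@H]12 | intermediate
26 | diol | C=C1C(=O)O[C@@H]2CC(C)=C([C@@H](C)CCCO)[C@@H](O)[C@H]12 | intermediate
27 | CNP0509808.1 | C=C1C(=O)O[C@@H]2CC(C)=C([C@@H](C)CCCOC(=O)C(C)C)[C@@H](OC(=O)C(C)C)[C@H]12 | target

**Count and risks**

Total steps: 17 (steps 1–5 aldehyde branch, step 6 imide branch, steps 7–17 main line). Longest linear sequence: 16 steps (1–5, then 7–17).

Steps most likely to fail: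

Step 13 (ring-closing metathesis). The ruthenacyclobutane must join two fully substituted carbons next to the C6 silyloxy group and the C4 branch. It may therefore not form at a useful rate, so that catalyst decay, dimerisation through the methallyl group or double-bond migration take over. Fallback, setting out from 20: ozonolysis of both 1,1-disubstituted alkenes (O3, CH2Cl2/MeOH, −78 °C; Me2S) gives the C5,C10-diketone F1. An intramolecular McMurry coupling (TiCl3(DME)1.5, Zn–Cu couple, DME, reflux, slow addition) then forms the same C5=C10 bond by reductive carbonyl coupling. The two ketones should couple faster than low-valent titanium attacks the lactone, though loss of the α-silyloxy group is a known side reaction to watch. The route is rejoined at 21.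

Step 11 (methallylboration). The reagent must override the intrinsic Felkin bias of the α-branched aldehyde, so facial selectivity may be poor, and the aldehyde may epimerise at C7 before it reacts. Fallback, setting out from 16: direct addition of 17 (THF, −78 °C) without the chiral borane gives 19 mixed with its C8 epimer F2. The mixture is oxidised (Dess–Martin periodinane, NaHCO3, CH2Cl2) to the β,γ-unsaturated ketone F3. Reduction with LiBH(s-Bu)3 (THF, −78 °C) then delivers hydride under Felkin–Anh control anti to the C6 branch, the same sense that gives cis-4,5-disubstituted γ-lactones from 3-substituted 4-oxo esters, which is the 7,8-anti alcohol. The route is rejoined at 19.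

Step 12 (lactonisation). Acyl substitution at the hindered tert-butyl ester may be slow, so that acid-induced loss of a silyl ether or migration of the methallyl double bond competes. Fallback, setting out from 19: TMSOTf/2,6-lutidine (CH2Cl2, 0 °C) converts the tert-butyl ester into the silyl ester with loss of isobutene, and mild aqueous methanolic work-up gives the hydroxy acid F4. This is closed by carbodiimide activation (EDC·HCl, DMAP, CH2Cl2, 0 °C), rejoining the route at 20.

Further compounds
F1 | step 13 | (4R,5R)-4-{(1S,3S)-1-[(tert-butyldimethylsilyl)oxy]-6-[(tert-butyldiphenylsilyl)oxy]-3-methyl-2-oxohexyl}-5-(2-oxopropyl)oxolan-2-one | CC(=O)C[C@H]1OC(=O)C[C@H]1[C@H](O[Si](C)(C)C(C)(C)C)C(=O)[C@@H](C)CCCO[Si](c1ccccc1)(c1ccccc1)C(C)(C)C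
F2 | step 11 | C8 epimer of 19, (1S)-1-hydroxy-3-methylbut-3-en-1-yl side chain | C=C(C)C[C@H](O)[C@@H](CC(=O)OC(C)(C)C)[C@H](O[Si](C)(C)C(C)(C)C)C(=C)[C@@H](C)CCCO[Si](c1ccccc1)(c1ccccc1)C(C)(C)C
F3 | step 11 | C8 ketone, tert-butyl (3S,4S,6S)-4-[(tert-butyldimethylsilyl)oxy]-9-[(tert-butyldiphenylsilyl)oxy]-6-methyl-3-(3-methylbut-3-enoyl)-5-methylidenenonanoate | C=C(C)CC(=O)[C@@H](CC(=O)OC(C)(C)C)[C@H](O[Si](C)(C)C(C)(C)C)C(=C)[C@@H](C)CCCO[Si](c1ccccc1)(c1ccccc1)C(C)(C)C
F4 | step 12 | γ-hydroxy acid corresponding to 19 | C=C(C)C[C@@H](O)[C@@H](CC(=O)O)[C@H](O[Si](C)(C)C(C)(C)C)C(=C)[C@@H](C)CCCO[Si](c1ccccc1)(c1ccccc1)C(C)(C)C
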